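Everything rests on disconnecting the C4–C5 bond and the C5–O bond of the oxirane (ring numbering: C1 heptenyl-bearing, C2 hydroxymethyl-bearing, C3 carbinol, C4 and C5 oxirane carbons, C6 ketone). The key step exploits that the C4–C5 oxirane is α,β to the C6 ketone with C5 fully substituted: an intramolecular Darzens reaction closes the cyclohexenone ring and the oxirane ring in one operation and sets C4 and C5. Its precursor is an open-chain Z-tetrasubstituted dienone carrying the C5 chloride and the C4 aldehyde; O3 and the oxygen of the C2 hydroxymethyl group are tied as an acetonide, which holds O3 pseudo-equatorial and so steers the oxirane cis to it.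

Key step: step 16

Remarks on the chemistry
- C2′ is the hydroxymethyl carbon on C2 and O3 the oxygen on C3; the target is 3S,4S,5S in this numbering, with the oxirane oxygen cis to the C3 hydroxyl.
- C6 is carried as a racemic carbinol (7 to 23) and C5–Cl as an epimer mixture (26 to 28); both centres are erased (steps 12 and 16), so these compounds are mixtures at those positions only.
- (tert-Butyldimethylsilyloxy)acetaldehyde 16 is assumed to be purchased.

Step 1
Reactants: 1 propargyl alcohol
Product: 2 triethyl(prop-2-yn-1-yloxy)silane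
Conditions: TESCl, imidazole, CH2Cl2, 0 °C
Reagents that add atoms: chlorotriethylsilane, CC[Si](CC)(CC)Cl
Why: Silyl ether formation at a primary alcohol; the TES group survives the organometallic steps and can later be removed by mild acid beside a primary TBS ether.

Step 2
Reactants: 3 5-bromo-2-methylpent-2-ene
Product: 5 5-methylhex-4-enal, via 4-methylpent-3-enylmagnesium bromide 4 (not isolated)
Conditions: Mg, THF, 40 °C; DMF, 0 °C → rt; aq. HCl
Reagents that add atoms: N,N-dimethylformamide, CN(C)C=O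
Why: Bouveault aldehyde synthesis, in which the Grignard reagent adds once to DMF and the aldehyde is released only on acidic work-up, supplying C6, C5 and the prenyl terminus.

Step 3
Reactants: 2 triethyl(prop-2-yn-1-yloxy)silane, 5 5-methylhex-4-enal
Product: 7 8-methyl-1-(triethylsilyloxy)non-7-en-2-yn-4-ol (racemic), via lithium acetylide 6 (not isolated)
Conditions: 2, n-BuLi, THF, −78 °C; 5, −78 °C; H2O
Reagents that add atoms: none
Why: 1,2-Addition of a lithium acetylide to an aldehyde; the new C6 centre needs no control because it is oxidised later.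

Step 4
Reactants: 8 hept-1-yne
Product: 10 (E)-1-iodohept-1-ene, via E-heptenylalane 9 (not isolated)
Conditions: iBu2AlH, hexane, 50 °C; I2, THF, −50 °C → rt
Reagents that add atoms: iodine, II
Why: Hydroalumination–iodination of a terminal alkyne, where syn addition of Al–H and iodinolysis with retention should give the E-iodoalkene.

Step 5
Reactants: 7 8-methyl-1-(triethylsilyloxy)non-7-en-2-yn-4-ol, 10 (E)-1-iodohept-1-ene
Product: 14 (7Z,8E)-7-[1-iodo-2-(triethylsilyloxy)ethylidene]-2-methyltetradeca-2,8-dien-6-ol, via E-heptenyllithium 11 (not isolated), via E-heptenylmagnesium bromide 12 (not isolated), via oxamagnesacycle 13 (not isolated)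
Conditions: 10, t-BuLi (2 equiv), THF, −78 °C; MgBr2·OEt2, → 0 °C; 7 premixed with iPrMgCl (1 equiv), then 65 °C; I2, −78 → 0 °C; H2O
Reagents that add atoms: iodine, II
Why: Hydroxyl-directed anti-carbomagnesiation of a propargylic alcohol, in which the magnesium alkoxide delivers the alkenyl group to C1 and holds magnesium on C2 in a five-membered chelate cis to C6, so that iodinolysis with retention should give iodine cis to the C6 arm and heptenyl cis to C2′ (Li–I exchange and transmetalation keep the E geometry of the Grignard reagent).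

Step 6
Reactants: 14 (7Z,8E)-7-[1-iodo-2-(triethylsilyloxy)ethylidene]-2-methyltetradeca-2,8-dien-6-ol
Product: 15 (7Z,8E)-7-[1-iodo-2-(triethylsilyloxy)ethylidene]-6-(4-methoxybenzyloxy)-2-methyltetradeca-2,8-diene
Conditions: NaH, PMBCl, nBu4NI (cat.), DMF, 0 °C → rt
Reagents that add atoms: 4-methoxybenzyl chloride, COc1ccc(CCl)cc1
Why: Williamson ether synthesis; a benzyl-type ether is chosen because a silyl ether on this oxygen, cis to the coming C2–Li bond, would invite 1,4 O→C silyl migration (retro-Brook rearrangement).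

Step 7
Reactants: 15 (7Z,8E)-7-[1-iodo-2-(triethylsilyloxy)ethylidene]-6-(4-methoxybenzyloxy)-2-methyltetradeca-2,8-diene, 16 (tert-butyldimethylsilyloxy)acetaldehyde
Product: 18 (3Z,5E)-1-(tert-butyldimethylsilyloxy)-4-[1-(4-methoxybenzyloxy)-5-methylhex-4-enyl]-3-[(triethylsilyloxy)methyl]undeca-3,5-dien-2-ol (diastereomer mixture), via alkenyllithium 17 (not isolated)
Conditions: t-BuLi (2.1 equiv), Et2O, −78 °C; 16, −78 °C; H2O
Reagents that add atoms: none
Why: Iodine–lithium exchange with retention of alkene geometry and 1,2-addition of the alkenyllithium to the aldehyde form the C2–C3 bond; the carbinol centre is reset in steps 8 and 9.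

Step 8
Reactants: 18 (3Z,5E)-1-(tert-butyldimethylsilyloxy)-4-[1-(4-methoxybenzyloxy)-5-methylhex-4-enyl]-3-[(triethylsilyloxy)methyl]undeca-3,5-dien-2-ol
Product: 19 (3Z,5E)-1-(tert-butyldimethylsilyloxy)-4-[1-(4-methoxybenzyloxy)-5-methylhex-4-enyl]-3-[(triethylsilyloxy)methyl]undeca-3,5-dien-2-one
Conditions: Dess–Martin periodinane, NaHCO3, CH2Cl2, 0 °C → rt
Reagents that add atoms: none
Why: Dess–Martin oxidation of a secondary allylic alcohol under buffered conditions that leave silyl and PMB ethers untouched.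

Step 9
Reactants: 19 (3Z,5E)-1-(tert-butyldimethylsilyloxy)-4-[1-(4-methoxybenzyloxy)-5-methylhex-4-enyl]-3-[(triethylsilyloxy)methyl]undeca-3,5-dien-2-one
Product: 20 (2S,3Z,5E)-1-(tert-butyldimethylsilyloxy)-4-[1-(4-methoxybenzyloxy)-5-methylhex-4-enyl]-3-[(triethylsilyloxy)methyl]undeca-3,5-dien-2-ol
Conditions: (S)-1-methyl-3,3-diphenyltetrahydro-1H,3H-pyrrolo[1,2-c][1,3,2]oxazaborole [(S)-Me-CBS, 0.3 equiv], catecholborane, toluene, −78 °C; MeOH; aq. NaOH wash
Reagents that add atoms: none
Why: Corey–Bakshi–Shibata reduction, in which the tetrasubstituted alkenyl group acts as the large and CH2OTBS as the small substituent, so the (S)-catalyst should give the S carbinol at C3 (the spatial analogue of (R)-1-phenylethanol, S here because CH2O outranks the alkenyl carbon); catecholborane avoids hydroboration of the alkenes.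

Step 10
Reactants: 20 (2S,3Z,5E)-1-(tert-butyldimethylsilyloxy)-4-[1-(4-methoxybenzyloxy)-5-methylhex-4-enyl]-3-[(triethylsilyloxy)methyl]undeca-3,5-dien-2-ol
Product: 22 (4S,5Z)-4-[(tert-butyldimethylsilyloxy)methyl]-5-{(2E)-1-[1-(4-methoxybenzyloxy)-5-methylhex-4-enyl]oct-2-enylidene}-2,2-dimethyl-1,3-dioxane, via diol 21 (not isolated)
Conditions: PPTS, MeOH, 0 °C; evaporate; 2,2-dimethoxypropane, acetone, PPTS, rt
Reagents that add atoms: 2,2-dimethoxypropane, COC(C)(C)OC
Why: Acid-catalysed methanolysis of the primary TES ether (primary TBS and PMB ethers resist PPTS) followed by ketalisation of the 1,3-diol gives the six-membered isopropylidene acetal that fixes O3 for the key step.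

Step 11
Reactants: 22 (4S,5Z)-4-[(tert-butyldimethylsilyloxy)methyl]-5-{(2E)-1-[1-(4-methoxybenzyloxy)-5-methylhex-4-enyl]oct-2-enylidene}-2,2-dimethyl-1,3-dioxane
Product: 23 (4S,5Z)-4-[(tert-butyldimethylsilyloxy)methyl]-5-[(2E)-1-(1-hydroxy-5-methylhex-4-enyl)oct-2-enylidene]-2,2-dimethyl-1,3-dioxane
Conditions: DDQ, CH2Cl2/pH 7 buffer, 0 °C
Reagents that add atoms: none
Why: Oxidative cleavage of a PMB ether by DDQ (hydride abstraction to the oxocarbenium ion, then hydrolysis) under buffered conditions that spare the acetonide and the TBS ether.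

Step 12
Reactants: 23 (4S,5Z)-4-[(tert-butyldimethylsilyloxy)methyl]-5-[(2E)-1-(1-hydroxy-5-methylhex-4-enyl)oct-2-enylidene]-2,2-dimethyl-1,3-dioxane
Product: 24 (4S,5Z)-4-[(tert-butyldimethylsilyloxy)methyl]-2,2-dimethyl-5-[(2E)-1-(5-methylhex-4-enoyl)oct-2-enylidene]-1,3-dioxane
Conditions: Dess–Martin periodinane, NaHCO3, CH2Cl2, rt
Reagents that add atoms: none
Why: Dess–Martin oxidation of the secondary alcohol gives the C6 ketone and removes the only uncontrolled centre carried so far.

Step 13
Reactants: 24 (4S,5Z)-4-[(tert-butyldimethylsilyloxy)methyl]-2,2-dimethyl-5-[(2E)-1-(5-methylhex-4-enoyl)oct-2-enylidene]-1,3-dioxane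
Product: 26 (4S,5Z)-4-[(tert-butyldimethylsilyloxy)methyl]-5-[(2E)-1-(2-chloro-5-methylhex-4-enoyl)oct-2-enylidene]-2,2-dimethyl-1,3-dioxane (C5 epimers), via lithium enolate 25 (not isolated)
Conditions: LiN(SiMe3)2, THF, −78 °C; cannulate into NCS, THF, −78 °C; H2O
Reagents that add atoms: N-chlorosuccinimide, O=C1CCC(=O)N1Cl
Why: Kinetic deprotonation at C5 (C1 is sp2, so the ketone has no other α-hydrogen) and electrophilic chlorination of the lithium enolate, with inverse addition to limit dichlorination.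

Step 14
Reactants: 26 (4S,5Z)-4-[(tert-butyldimethylsilyloxy)methyl]-5-[(2E)-1-(2-chloro-5-methylhex-4-enoyl)oct-2-enylidene]-2,2-dimethyl-1,3-dioxane
Product: 27 [(4S,5Z)-5-[(2E)-1-(2-chloro-5-methylhex-4-enoyl)oct-2-enylidene]-2,2-dimethyl-1,3-dioxan-4-yl]methanol
Conditions: HF·pyridine, pyridine, THF, 0 °C
Reagents that add atoms: none
Why: Fluoride-mediated cleavage of the primary TBS ether under buffered, non-basic conditions that should leave the α-chloro ketone and the acetonide untouched.

Step 15
Reactants: 27 [(4S,5Z)-5-[(2E)-1-(2-chloro-5-methylhex-4-enoyl)oct-2-enylidene]-2,2-dimethyl-1,3-dioxan-4-yl]methanol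
Product: 28 (4S,5Z)-5-[(2E)-1-(2-chloro-5-methylhex-4-enoyl)oct-2-enylidene]-2,2-dimethyl-1,3-dioxane-4-carbaldehyde
Conditions: Dess–Martin periodinane, NaHCO3, CH2Cl2, 0 °C
Reagents that add atoms: none
Why: Buffered Dess–Martin oxidation gives the α-alkoxy aldehyde without base, so C3 should not epimerise; the aldehyde is used at once.

Step 16
Reactants: 28 (4S,5Z)-5-[(2E)-1-(2-chloro-5-methylhex-4-enoyl)oct-2-enylidene]-2,2-dimethyl-1,3-dioxane-4-carbaldehyde
Product: 31 epoxy enone acetonide (3S,4S,5S; cyclohex-1-en-6-one with 4,5-oxirane; O3 and C2′–O joined as a 2,2-dimethyl-1,3-dioxane; (E)-hept-1-enyl on C1; 3-methylbut-2-enyl on C5), via potassium enolate 29 (not isolated), via chloro aldolate 30 (not isolated)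
Conditions: KN(SiMe3)2 (1.05 equiv), THF, −78 → −30 °C; pH 7 buffer
Reagents that add atoms: none
Why: The base removes the C5 hydrogen of the α-chloro ketone, the enolate adds to the C4 aldehyde and the C4 alkoxide displaces chloride at C5 with inversion, which is an intramolecular Darzens condensation of an α-halo ketone with an aldehyde. The carbocycle closes in a 6-(enolendo)-exo-trig aldol step (the enolate C5=C6 bond lies inside the forming ring) and the oxirane in a 3-exo-tet substitution. The aldol step is reversible and only the aldolate with an axial C4 oxygen anti-periplanar to an axial C5–Cl can close, so C5 is fixed by the substitution and the ring fusion is necessarily cis. C4 is controlled by C3 through the dioxane ring: the acetal keeps O3 near the plane of the C1=C2 bond (pseudo-equatorial) and the C3 hydrogen pseudo-axial, so the axial C4 oxygen of the closing half-chair lies on the face of O3 and the oxirane should form cis to O3. The step needs enolisation at C5 in preference to deprotonation at C3 (α to the aldehyde); the less hindered secondary C5–H acidified by chlorine, a bulky amide base in slight excess at −78 °C and the fast closure of two arms already held cis by the Z-alkene are relied on for this.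

Step 17
Reactants: 31 epoxy enone acetonide
Product: 32 E-allylic alcohol (as 31 with (E)-4-hydroxy-3-methylbut-2-enyl on C5)
Conditions: SeO2 (0.5 equiv), t-BuOOH, CH2Cl2, 0 °C → rt
Reagents that add atoms: tert-butyl hydroperoxide, CC(C)(C)OO (terminal oxidant; the oxygen is passed on through SeO2, O=[Se]=O)
Why: Riley allylic oxidation (ene reaction, then [2,3]-sigmatropic shift) should occur at the electron-rich trisubstituted alkene and at the methyl group trans to the chain, giving the E-allylic alcohol, while the electron-poor dienone should not compete; any enal formed alongside converges in step 18.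

Step 18
Reactants: 32 E-allylic alcohol
Product: 33 E-enal (as 31 with (E)-3-methyl-4-oxobut-2-enyl on C5)
Conditions: MnO2, CH2Cl2, rt
Reagents that add atoms: none
Why: MnO2 oxidises allylic alcohols selectively and should give the enal without touching the rest of the molecule.

Step 19
Reactants: 33 E-enal
Product: 34 acid acetonide (as 31 with (E)-3-carboxybut-2-enyl on C5)
Conditions: NaClO2, NaH2PO4, 2-methylbut-2-ene, t-BuOH/H2O, 0 °C
Reagents that add atoms: sodium chlorite, [Na+].[O-]Cl=O
Why: Pinnick oxidation of the enal with a hypochlorite scavenger should leave oxirane, enone and acetonide intact and keep the E-alkene.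

Step 20
Reactants: 34 acid acetonide
Product: 35 target acid (3S,4S,5S)
Conditions: 1 M aq. HCl, THF, 0 °C → rt
Reagents that add atoms: none
Why: Acid-catalysed acetal hydrolysis frees the C3 hydroxyl and the hydroxymethyl group; the oxirane, next to the ketone and flanked by electron-poor carbons, should resist dilute acid.

Compound list
1 | propargyl alcohol | C#CCO | starting material
2 | triethyl(prop-2-yn-1-yloxy)silane | C#CCO[Si](CC)(CC)CC | intermediate
3 | 5-bromo-2-methylpent-2-ene | CC(C)=CCCBr | starting material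
4 | 4-methylpent-3-enylmagnesium bromide (not isolated) | CC(C)=CCC[Mg]Br | intermediate
5 | 5-methylhex-4-enal | CC(C)=CCCC=O | intermediate
6 | [3-(triethylsilyloxy)prop-1-ynyl]lithium (not isolated) | [Li]C#CCO[Si](CC)(CC)CC | intermediate
7 | 8-methyl-1-(triethylsilyloxy)non-7-en-2-yn-4-ol, racemic | CC(C)=CCCC(O)C#CCO[Si](CC)(CC)CC | intermediate
8 | hept-1-yne | CCCCCC#C | starting material
9 | (E)-hept-1-enyl(diisobutyl)alane (not isolated) | CCCCC/C=C/[Al](CC(C)C)CC(C)C | intermediate
10 | (E)-1-iodohept-1-ene | CCCCC/C=C/I | intermediate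
11 | (E)-hept-1-enyllithium (not isolated) | CCCCC/C=C/[Li] | intermediate
12 | (E)-hept-1-enylmagnesium bromide (not isolated) | CCCCC/C=C/[Mg]Br | intermediate
13 | 2,5-dihydro-1,2-oxamagnesole chelate, Mg bridging C2 and the C6 oxygen (not isolated) | CCCCC/C=C/C1=C(CO[Si](CC)(CC)CC)[Mg]OC1CCC=C(C)C | intermediate
14 | (7Z,8E)-7-[1-iodo-2-(triethylsilyloxy)ethylidene]-2-methyltetradeca-2,8-dien-6-ol, racemic at C6 | CCCCC/C=C/C(C(O)CCC=C(C)C)=C(/I)CO[Si](CC)(CC)CC | intermediate
15 | (7Z,8E)-7-[1-iodo-2-(triethylsilyloxy)ethylidene]-6-(4-methoxybenzyloxy)-2-methyltetradeca-2,8-diene | CCCCC/C=C/C(C(OCc1ccc(OC)cc1)CCC=C(C)C)=C(/I)CO[Si](CC)(CC)CC | intermediate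
16 | (tert-butyldimethylsilyloxy)acetaldehyde | O=CCO[Si](C)(C)C(C)(C)C | starting material
17 | alkenyllithium from 15, Li on C2 in place of I (not isolated) | CCCCC/C=C/C(C(OCc1ccc(OC)cc1)CCC=C(C)C)=C(/[Li])CO[Si](CC)(CC)CC | intermediate
18 | (3Z,5E)-1-(tert-butyldimethylsilyloxy)-4-[1-(4-methoxybenzyloxy)-5-methylhex-4-enyl]-3-[(triethylsilyloxy)methyl]undeca-3,5-dien-2-ol, diastereomer mixture | CCCCC/C=C/C(C(OCc1ccc(OC)cc1)CCC=C(C)C)=C(CO[Si](CC)(CC)CC)/C(O)CO[Si](C)(C)C(C)(C)C | intermediate
19 | (3Z,5E)-1-(tert-butyldimethylsilyloxy)-4-[1-(4-methoxybenzyloxy)-5-methylhex-4-enyl]-3-[(triethylsilyloxy)methyl]undeca-3,5-dien-2-one | CCCCC/C=C/C(C(OCc1ccc(OC)cc1)CCC=C(C)C)=C(CO[Si](CC)(CC)CC)/C(=O)CO[Si](C)(C)C(C)(C)C | intermediate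
20 | (2S,3Z,5E)-1-(tert-butyldimethylsilyloxy)-4-[1-(4-methoxybenzyloxy)-5-methylhex-4-enyl]-3-[(triethylsilyloxy)methyl]undeca-3,5-dien-2-ol | CCCCC/C=C/C(C(OCc1ccc(OC)cc1)CCC=C(C)C)=C(CO[Si](CC)(CC)CC)/[C@H](O)CO[Si](C)(C)C(C)(C)C | intermediate
21 | (2S,3Z,5E)-1-(tert-butyldimethylsilyloxy)-3-(hydroxymethyl)-4-[1-(4-methoxybenzyloxy)-5-methylhex-4-enyl]undeca-3,5-dien-2-ol (not isolated) | CCCCC/C=C/C(C(OCc1ccc(OC)cc1)CCC=C(C)C)=C(CO)/[C@H](O)CO[Si](C)(C)C(C)(C)C | intermediate
22 | (4S,5Z)-4-[(tert-butyldimethylsilyloxy)methyl]-5-{(2E)-1-[1-(4-methoxybenzyloxy)-5-methylhex-4-enyl]oct-2-enylidene}-2,2-dimethyl-1,3-dioxane | CCCCC/C=C/C(C(OCc1ccc(OC)cc1)CCC=C(C)C)=C1/[C@@H](CO[Si](C)(C)C(C)(C)C)OC(C)(C)OC1 | intermediate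
23 | (4S,5Z)-4-[(tert-butyldimethylsilyloxy)methyl]-5-[(2E)-1-(1-hydroxy-5-methylhex-4-enyl)oct-2-enylidene]-2,2-dimethyl-1,3-dioxane | CCCCC/C=C/C(C(O)CCC=C(C)C)=C1/[C@@H](CO[Si](C)(C)C(C)(C)C)OC(C)(C)OC1 | intermediate
24 | (4S,5Z)-4-[(tert-butyldimethylsilyloxy)methyl]-2,2-dimethyl-5-[(2E)-1-(5-methylhex-4-enoyl)oct-2-enylidene]-1,3-dioxane | CCCCC/C=C/C(C(=O)CCC=C(C)C)=C1/[C@@H](CO[Si](C)(C)C(C)(C)C)OC(C)(C)OC1 | intermediate
25 | lithium enolate of 24, C5=C6–OLi (not isolated) | CCCCC/C=C/C(C(O[Li])=CCC=C(C)C)=C1/[C@@H](CO[Si](C)(C)C(C)(C)C)OC(C)(C)OC1 | intermediate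
26 | (4S,5Z)-4-[(tert-butyldimethylsilyloxy)methyl]-5-[(2E)-1-(2-chloro-5-methylhex-4-enoyl)oct-2-enylidene]-2,2-dimethyl-1,3-dioxane, C5 epimers | CCCCC/C=C/C(C(=O)C(Cl)CC=C(C)C)=C1/[C@@H](CO[Si](C)(C)C(C)(C)C)OC(C)(C)OC1 | intermediate
27 | [(4S,5Z)-5-[(2E)-1-(2-chloro-5-methylhex-4-enoyl)oct-2-enylidene]-2,2-dimethyl-1,3-dioxan-4-yl]methanol | CCCCC/C=C/C(C(=O)C(Cl)CC=C(C)C)=C1/[C@@H](CO)OC(C)(C)OC1 | intermediate
28 | (4S,5Z)-5-[(2E)-1-(2-chloro-5-methylhex-4-enoyl)oct-2-enylidene]-2,2-dimethyl-1,3-dioxane-4-carbaldehyde (key-step precursor) | CCCCC/C=C/C(C(=O)C(Cl)CC=C(C)C)=C1/[C@@H](C=O)OC(C)(C)OC1 | intermediate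
29 | potassium enolate of 28, C5=C6–OK with chlorine on C5 (not isolated) | CCCCC/C=C/C(C(O[K])=C(Cl)CC=C(C)C)=C1/[C@@H](C=O)OC(C)(C)OC1 | intermediate
30 | potassium chloro aldolate, ring closed, C4–OK cis to O3 and anti to C5–Cl (not isolated) | CCCCC/C=C/C1=C2COC(C)(C)O[C@@H]2[C@H](O[K])[C@](Cl)(CC=C(C)C)C1=O | intermediate
31 | epoxy enone acetonide, 3S,4S,5S, prenyl on C5 (key-step product) | CCCCC/C=C/C1=C2COC(C)(C)O[C@@H]2[C@@H]3O[C@]3(CC=C(C)C)C1=O | intermediate
32 | E-allylic alcohol, (E)-4-hydroxy-3-methylbut-2-enyl on C5 | CCCCC/C=C/C1=C2COC(C)(C)O[C@@H]2[C@@H]3O[C@]3(C/C=C(\C)CO)C1=O | intermediate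
33 | E-enal, (E)-3-methyl-4-oxobut-2-enyl on C5 | CCCCC/C=C/C1=C2COC(C)(C)O[C@@H]2[C@@H]3O[C@]3(C/C=C(\C)C=O)C1=O | intermediate
34 | acid acetonide, (E)-3-carboxybut-2-enyl on C5 | CCCCC/C=C/C1=C2COC(C)(C)O[C@@H]2[C@@H]3O[C@]3(C/C=C(\C)C(=O)O)C1=O | intermediate
35 | target acid | CCCCC/C=C/C1=C(CO)[C@H](O)[C@@H]2O[C@]2(C/C=C(\C)C(=O)O)C1=O | target

Total step count: 20. Longest linear sequence: 18 steps (steps 1 or 2, then 3 and 5 to 20).

Steps most likely to fail

Step 16. The base may remove the C3 hydrogen (α to the aldehyde) in competition with the C5 hydrogen, which would scramble C3, or the product may be degraded by deprotonation at C3 (now γ to the enone) and opening of the oxirane. The fallback sets out from 26 and returns at 31; it makes the enolate by reduction instead of deprotonation. A second enolate chlorination of 26 (LiN(SiMe3)2, then NCS, THF, −78 °C) would give the α,α-dichloro ketone F1. HF·pyridine and then buffered Dess–Martin oxidation, as in steps 14 and 15, would give the dichloro keto alcohol F2 and the dichloro keto aldehyde F3. SmI2 (2 equiv, THF, −78 °C) would cleave one C–Cl bond to the α-chloro samarium enolate, which closes the carbocycle in an intramolecular Reformatsky-type aldol reaction and gives the chlorohydrin F4 after protonation; no Brønsted base is present while the C3 hydrogen is α to an aldehyde. K2CO3 in MeCN at 0 °C would then close the oxirane of F4 to 31 by the same 3-exo-tet displacement.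

Step 5. The alkenylmagnesium chelate 13 may lose the silyloxy group on C2′ by β-elimination to an allene, or the substituted alkenyl Grignard reagent may add too slowly to the hindered alkoxide. The fallback sets out from 7 and returns at 14; it installs the two alkene substituents by halogenation and cross-coupling. Anti addition of I2 to the alkyne of 7 (CH2Cl2, rt, dark) would give the E-diiodide F5. Methanolysis of the TES ether (PPTS, MeOH) would give the diiodo diol F6, and 2,2,6,6-tetramethylpiperidin-1-oxyl with PhI(OAc)2 would oxidise only the primary alcohol to the diiodo enal F7. In F7 the C1 iodide is β to the aldehyde and is the one expected to undergo oxidative addition, so Suzuki–Miyaura coupling with purchased (E)-hept-1-enylboronic acid (Pd(PPh3)4, K3PO4, THF/H2O) would give the iodo dienal F8 with retention of both alkene geometries. Luche reduction (NaBH4, CeCl3·7H2O, MeOH, −40 °C) would give the iodo diene diol F9, and silylation of its primary alcohol (TESCl, imidazole, −78 °C) would return 14.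

Step 17. Oxidation at other allylic positions (the C3 hydrogen, the allylic CH2 of the heptenyl chain), over-oxidation, or loss of the acetonide under the acidic selenium conditions may give mixtures late in the route. The fallback sets out from 31 and returns at 34; it rebuilds the terminus by cleavage and olefination. Lemieux–Johnson oxidation (OsO4 cat., NaIO4, 2,6-lutidine, dioxane/H2O) would cleave the electron-rich trisubstituted alkene of 31 in preference to the electron-poor dienone and give the aldehyde F10. Wittig reaction with the stabilised ylide allyl 2-(triphenylphosphoranylidene)propanoate (made from allyl 2-bromopropanoate and PPh3; CH2Cl2, rt) would give the E-configured allyl ester F11. Pd(PPh3)4 with morpholine would remove the allyl group under neutral conditions and give 34, so three steps replace steps 17 to 19.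

Further compounds
F1 | step 16 | α,α-dichloro ketone, as 26 with a second chlorine on C5 | CCCCC/C=C/C(C(=O)C(Cl)(Cl)CC=C(C)C)=C1/[C@@H](CO[Si](C)(C)C(C)(C)C)OC(C)(C)OC1
F2 | step 16 | dichloro keto alcohol, as 27 with a second chlorine on C5 | CCCCC/C=C/C(C(=O)C(Cl)(Cl)CC=C(C)C)=C1/[C@@H](CO)OC(C)(C)OC1
F3 | step 16 | dichloro keto aldehyde, as 28 with a second chlorine on C5 | CCCCC/C=C/C(C(=O)C(Cl)(Cl)CC=C(C)C)=C1/[C@@H](C=O)OC(C)(C)OC1
F4 | step 16 | chlorohydrin, protonated form of 30 (C4–OH cis to O3, C5–Cl anti to it) | CCCCC/C=C/C1=C2COC(C)(C)O[C@@H]2[C@H](O)[C@](Cl)(CC=C(C)C)C1=O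
F5 | step 5 | (E)-2,3-diiodo-8-methyl-1-(triethylsilyloxy)nona-2,7-dien-4-ol | CC(C)=CCCC(O)/C(I)=C(\I)CO[Si](CC)(CC)CC
F6 | step 5 | (E)-2,3-diiodo-8-methylnona-2,7-diene-1,4-diol | CC(C)=CCCC(O)/C(I)=C(\I)CO
F7 | step 5 | (E)-4-hydroxy-2,3-diiodo-8-methylnona-2,7-dienal | CC(C)=CCCC(O)/C(I)=C(\I)C=O
F8 | step 5 | (2Z,4E)-3-(1-hydroxy-5-methylhex-4-enyl)-2-iododeca-2,4-dienal | CCCCC/C=C/C(C(O)CCC=C(C)C)=C(/I)C=O
F9 | step 5 | (2Z,4E)-3-(1-hydroxy-5-methylhex-4-enyl)-2-iododeca-2,4-dien-1-ol | CCCCC/C=C/C(C(O)CCC=C(C)C)=C(/I)CO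
F10 | step 17 | aldehyde, as 31 with 2-oxoethyl on C5 in place of the prenyl group | CCCCC/C=C/C1=C2COC(C)(C)O[C@@H]2[C@@H]3O[C@]3(CC=O)C1=O
F11 | step 17 | allyl ester of 34 | CCCCC/C=C/C1=C2COC(C)(C)O[C@@H]2[C@@H]3O[C@]3(C/C=C(\C)C(=O)OCC=C)C1=O
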